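## Retrosynthetic overview

1. Locants follow chroman numbering in both isoflavan units. Upper unit: rings A (benzo), C (pyran), B (3-hydroxy-2,4-dimethoxyphenyl on C3). Lower unit: rings D (benzo), F (pyran), E (the aryl ring on its C3, which also carries C4 of the upper unit).
2. Enabling feature: in the upper unit, O1–C8a(=C4a)–C4 of rings A/C is a latent o-quinone methide, because C4 is doubly benzylic and para-related through C4a to the C7 oxygen; C2–C3(ring B) is a latent arylacetaldehyde enamine. Ring C is therefore cut at O1–C2 and C3–C4, and the C4–ring E bond is cut in the same operation (aryllithium + O-Boc salicylaldehyde).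
3. After the key step only the lactol OH at C2 (Et3SiH/BF3·OEt2) and four benzyl ethers (H2, Pd/C) have to be removed.
4. Lower unit: ring F by Mitsunobu O1–C2 closure; its C3 stereocentre by Evans alkylation of a ring E arylacetyl imide with a ring D benzylic bromide; the ring E oxygen pattern by C–H borylation/oxidation of a 2-bromo-3-methoxyphenylacetate.
5. Order of ring formation: ring F (step 13), then ring C (step 19); rings A, B, D and E come from commercial arenes.

Key step: step 19

## Route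

Step 1
Reactants: 1 2-bromo-3-methoxybenzoic acid
Product: 3 1-(2-bromo-3-methoxyphenyl)-2-diazoethan-1-one, via acid chloride 2 (not isolated)
Conditions: (COCl)2, cat. DMF, CH2Cl2, 0 °C to rt; evaporate; Me3SiCHN2, THF/MeCN, 0 °C to rt
Reagents that add atoms: trimethylsilyldiazomethane, C[Si](C)(C)C=[N+]=[N-]
Why: First stage of an Arndt–Eistert homologation: the acid chloride acylates the diazoalkane carbon and chloride removes the silyl group, which should give the α-diazoketone without touching the aryl bromide.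

Step 2
Reactants: 3 1-(2-bromo-3-methoxyphenyl)-2-diazoethan-1-one
Product: 4 methyl 2-(2-bromo-3-methoxyphenyl)acetate
Conditions: PhCO2Ag (10 mol %), Et3N, MeOH, rt
Reagents that add atoms: methanol, CO
Why: Silver-catalysed Wolff rearrangement to the arylketene and its capture by methanol should complete the Arndt–Eistert one-carbon homologation.

Step 3
Reactants: 4 methyl 2-(2-bromo-3-methoxyphenyl)acetate
Product: 6 methyl 2-(2-bromo-5-hydroxy-3-methoxyphenyl)acetate, via aryl boronate 5 (not isolated)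
Conditions: [Ir(OMe)(cod)]2 (1.5 mol %), 4,4'-di-tert-butyl-2,2'-bipyridine (3 mol %), B2pin2, THF, 70 °C; evaporate; KHSO5 (as 2KHSO5·KHSO4·K2SO4), acetone/H2O, rt
Reagents that add atoms: potassium peroxymonosulfate, [K+].[O-]S(=O)(=O)OO
Why: Iridium-catalysed C–H borylation is sterically governed and should take the only ring C–H without an ortho substituent (C5, meta to both CH2CO2Me and OMe), and oxidation of the C–B bond then places the phenol oxygen at exactly that position.

Step 4
Reactants: 6 methyl 2-(2-bromo-5-hydroxy-3-methoxyphenyl)acetate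
Product: 7 methyl 2-[5-(benzyloxy)-2-bromo-3-methoxyphenyl]acetate
Conditions: BnBr, K2CO3, DMF, rt
Reagents that add atoms: benzyl bromide, BrCc1ccccc1
Why: Williamson etherification of the phenoxide should be clean because K2CO3 does not deprotonate the ester α-CH2.

Step 5
Reactants: 7 methyl 2-[5-(benzyloxy)-2-bromo-3-methoxyphenyl]acetate
Product: 8 2-[5-(benzyloxy)-2-bromo-3-methoxyphenyl]acetic acid
Conditions: LiOH, THF/H2O, rt; then 1 M HCl
Reagents that add atoms: lithium hydroxide, [Li+].[OH-]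
Why: Saponification of the methyl ester should proceed without affecting the benzyl ether or the aryl bromide.

Step 6
Reactants: 8 2-[5-(benzyloxy)-2-bromo-3-methoxyphenyl]acetic acid; 9 (4R)-4-benzyl-1,3-oxazolidin-2-one
Product: 11 (4R)-4-benzyl-3-{[5-(benzyloxy)-2-bromo-3-methoxyphenyl]acetyl}-1,3-oxazolidin-2-one, via mixed anhydride 10 (not isolated)
Conditions: t-BuCOCl, Et3N, THF, −20 °C; then 9, LiCl, −20 °C to rt
Reagents that add atoms: none
Why: N-Acylation of the oxazolidinone through the mixed pivalic anhydride (LiCl/Et3N variant) should give the imide without a strong base.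

Step 7
Reactants: 12 4-(benzyloxy)-2-hydroxybenzaldehyde
Product: 13 4-(benzyloxy)-2-[(tert-butyldimethylsilyl)oxy]benzaldehyde
Conditions: t-BuMe2SiCl, imidazole, DMF, rt
Reagents that add atoms: tert-butyldimethylsilyl chloride, CC(C)(C)[Si](C)(C)Cl
Why: Silylation of the phenol masks the oxygen that later closes ring F.

Step 8
Reactants: 13 4-(benzyloxy)-2-[(tert-butyldimethylsilyl)oxy]benzaldehyde
Product: 14 {4-(benzyloxy)-2-[(tert-butyldimethylsilyl)oxy]phenyl}methanol
Conditions: NaBH4, MeOH/THF, 0 °C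
Reagents that add atoms: none
Why: Borohydride reduction of the aldehyde should give the benzylic alcohol while the aryl silyl ether and the benzyl ether stay intact at 0 °C.

Step 9
Reactants: 14 {4-(benzyloxy)-2-[(tert-butyldimethylsilyl)oxy]phenyl}methanol
Product: 15 [5-(benzyloxy)-2-(bromomethyl)phenoxy](tert-butyl)dimethylsilane
Conditions: CBr4, PPh3, CH2Cl2, 0 °C; filtered through a short pad and used at once
Reagents that add atoms: carbon tetrabromide, BrC(Br)(Br)Br
Why: Appel bromination under neutral conditions should give the labile electron-rich benzylic bromide without acid that would ionise it.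

Step 10
Reactants: 11 (4R)-4-benzyl-3-{[5-(benzyloxy)-2-bromo-3-methoxyphenyl]acetyl}-1,3-oxazolidin-2-one; 15 [5-(benzyloxy)-2-(bromomethyl)phenoxy](tert-butyl)dimethylsilane
Product: 17 (4R)-4-benzyl-3-[(2R)-2-[5-(benzyloxy)-2-bromo-3-methoxyphenyl]-3-{4-(benzyloxy)-2-[(tert-butyldimethylsilyl)oxy]phenyl}propanoyl]-1,3-oxazolidin-2-one, via sodium enolate 16 (not isolated)
Conditions: NaN(SiMe3)2 (1.0 equiv), THF, −78 °C; then 15, −78 to −30 °C
Reagents that add atoms: none
Why: Evans asymmetric alkylation: the chelated (Z)-sodium enolate 16 is alkylated on the face opposite to the benzyl group of the (R)-auxiliary, which should set the (R)-configuration of the future lower C3.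

Step 11
Reactants: 17 (4R)-4-benzyl-3-[(2R)-2-[5-(benzyloxy)-2-bromo-3-methoxyphenyl]-3-{4-(benzyloxy)-2-[(tert-butyldimethylsilyl)oxy]phenyl}propanoyl]-1,3-oxazolidin-2-one
Product: 18 (2R)-2-[5-(benzyloxy)-2-bromo-3-methoxyphenyl]-3-{4-(benzyloxy)-2-[(tert-butyldimethylsilyl)oxy]phenyl}propan-1-ol
Conditions: LiBH4, MeOH (1 equiv), Et2O, 0 °C
Reagents that add atoms: none
Why: Reductive cleavage of the imide by hydride attack at the exocyclic carbonyl should release the primary alcohol without epimerising the α-aryl centre and returns the auxiliary.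

Step 12
Reactants: 18 (2R)-2-[5-(benzyloxy)-2-bromo-3-methoxyphenyl]-3-{4-(benzyloxy)-2-[(tert-butyldimethylsilyl)oxy]phenyl}propan-1-ol
Product: 19 5-(benzyloxy)-2-[(2R)-2-[5-(benzyloxy)-2-bromo-3-methoxyphenyl]-3-hydroxypropyl]phenol
Conditions: Bu4NF, THF, 0 °C
Reagents that add atoms: none
Why: Fluoride-mediated desilylation of the aryl silyl ether should free the phenol needed for ring closure.

Step 13
Reactants: 19 5-(benzyloxy)-2-[(2R)-2-[5-(benzyloxy)-2-bromo-3-methoxyphenyl]-3-hydroxypropyl]phenol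
Product: 20 (3R)-7-(benzyloxy)-3-[5-(benzyloxy)-2-bromo-3-methoxyphenyl]chromane
Conditions: PPh3, DIAD, THF, 0 °C to rt
Reagents that add atoms: none
Why: Intramolecular Mitsunobu etherification (phenol as acid, primary alcohol as electrophile, 6-exo-tet closure) should form ring F without involving the stereocentre.

Step 14
Reactants: 12 4-(benzyloxy)-2-hydroxybenzaldehyde
Product: 21 5-(benzyloxy)-2-formylphenyl tert-butyl carbonate
Conditions: Boc2O, iPr2NEt, DMAP (5 mol %), THF, rt
Reagents that add atoms: di-tert-butyl dicarbonate, CC(C)(C)OC(=O)OC(=O)OC(C)(C)C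
Why: DMAP-catalysed O-acylation of the phenol should give the ortho-Boc-oxy aldehyde that serves as the latent o-quinone methide.

Step 15
Reactants: 22 2,6-dimethoxyphenol
Product: 23 2-(benzyloxy)-1,3-dimethoxybenzene
Conditions: BnBr, K2CO3, DMF, 60 °C
Reagents that add atoms: benzyl bromide, BrCc1ccccc1
Why: Williamson etherification should protect the hindered phenol as the benzyl ether.

Step 16
Reactants: 23 2-(benzyloxy)-1,3-dimethoxybenzene
Product: 25 3-(benzyloxy)-2,4-dimethoxybenzaldehyde, via iminium salt 24 (not isolated)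
Conditions: POCl3, DMF, 0 to 80 °C; then H2O, 0 °C to rt
Reagents that add atoms: N,N-dimethylformamide, CN(C)C=O; water, O
Why: Vilsmeier–Haack formylation should occur para to one methoxy group and ortho to the other (the two such positions are equivalent by symmetry, and the central benzyloxy group is twisted out of conjugation).

Step 17
Reactants: 25 3-(benzyloxy)-2,4-dimethoxybenzaldehyde
Product: 27 2-[3-(benzyloxy)-2,4-dimethoxyphenyl]acetaldehyde, via enol ether 26 (not isolated)
Conditions: Ph3P(CH2OMe)Cl, KOtBu, THF, 0 °C to rt; then 2 M HCl, THF, 40 °C; used without storage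
Reagents that add atoms: (methoxymethyl)triphenylphosphonium chloride, COC[P+](c1ccccc1)(c1ccccc1)c1ccccc1.[Cl-]; water, O
Why: Wittig methoxymethylenation followed by acid hydrolysis of enol ether 26 should give the homologated arylacetaldehyde.

Step 18
Reactants: 27 2-[3-(benzyloxy)-2,4-dimethoxyphenyl]acetaldehyde; 28 (2R)-2-{diphenyl[(trimethylsilyl)oxy]methyl}pyrrolidine
Product: 29 (2R)-1-{(E)-2-[3-(benzyloxy)-2,4-dimethoxyphenyl]ethenyl}-2-{diphenyl[(trimethylsilyl)oxy]methyl}pyrrolidine
Conditions: 4 Å molecular sieves, toluene, rt; filter, evaporate, use directly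
Reagents that add atoms: none
Why: Enamine condensation of the secondary amine with the aldehyde should give the aryl-conjugated (E)-enamine, with the sieves taking up the water.

Step 19
Reactants: 20 (3R)-7-(benzyloxy)-3-[5-(benzyloxy)-2-bromo-3-methoxyphenyl]chromane; 21 5-(benzyloxy)-2-formylphenyl tert-butyl carbonate; 29 (2R)-1-{(E)-2-[3-(benzyloxy)-2,4-dimethoxyphenyl]ethenyl}-2-{diphenyl[(trimethylsilyl)oxy]methyl}pyrrolidine
Product: 35 (3R,4S)-7-(benzyloxy)-3-[3-(benzyloxy)-2,4-dimethoxyphenyl]-4-{4-(benzyloxy)-2-[(3R)-7-(benzyloxy)chroman-3-yl]-6-methoxyphenyl}chroman-2-ol (C2 epimers), via aryllithium 30 (not isolated), via lithium alkoxide 31 (not isolated), via phenoxide carbonate 32 (not isolated), via o-quinone methide 33 (not isolated), via aminal 34 (not isolated)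
Conditions: 20, t-BuLi (2.0 equiv), THF, −78 °C; 21 (1.1 equiv), −78 °C; 29 (1.5 equiv), then MgBr2·OEt2 (1.2 equiv), −78 to 0 °C; then aq. AcOH, rt
Reagents that add atoms: water, O
Why: Proposed new method: an anionic o-quinone methide cascade is intercepted by a preformed chiral enamine; Br/Li exchange gives 30, which adds to the formyl group of 21, alkoxide 31 takes the Boc group from the neighbouring phenol oxygen (32), and magnesium-assisted loss of tert-butyl carbonate releases the (E)-o-quinone methide 33, whose methide carbon (the future C4) is attacked by the aryl-bearing enamine carbon of 29 (C3–C4 bond) before the phenoxide oxygen closes on the iminium carbon (O1–C2 bond, aminal 34, hydrolysed to lactol 35 on work-up). The closest known reaction types are the three-component chroman synthesis from O-Boc salicylaldehydes, organometallic reagents and enol ethers or simple enamines, and the amine-catalysed formal [4+2] of aldehydes with o-quinone methides that gives trans-3,4-disubstituted chroman-2-ols; not yet shown is a stoichiometric diarylprolinol silyl ether enamine as the chiral 2π partner of the anionic cascade. Ring C closes as a formal inverse-electron-demand hetero-[4+2] (Michael addition, then 6-exo-trig attack of the phenoxide oxygen on the iminium carbon). C3 is controlled by the amine, whose Ph2C(OSiMe3) group blocks one face of the s-trans (E)-enamine, and C4 is controlled by the compact nitrogen-endo (synclinal) approach of the (E)-quinone methide to the open enamine face, which places the two aryl groups trans and should give (3R,4S). The step needs regioselectivity (secured by the nitrogen donor, which makes the aryl-bearing carbon the nucleophile, whereas a β-alkoxystyrene could react in either sense), trans selectivity (endo approach, backed by the fact that C3 stays epimerisable through the aminal and trans is the more stable 3,4-diaryl arrangement) and reagent control over the existing (R)-centre (that centre sits on a twisted 2,6-disubstituted aryl ring that can turn its small OMe edge to either face of the methide, so no strong substrate bias is expected). Easy formation of 33 is secured by the C7 benzyloxy group para to the benzylic carbon, and attack of the aryllithium at the aldehyde and not at the carbonate rests on the −78 °C addition.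

Step 20
Reactants: 35 (3R,4S)-7-(benzyloxy)-3-[3-(benzyloxy)-2,4-dimethoxyphenyl]-4-{4-(benzyloxy)-2-[(3R)-7-(benzyloxy)chroman-3-yl]-6-methoxyphenyl}chroman-2-ol
Product: 36 (3R,4S)-7-(benzyloxy)-3-[3-(benzyloxy)-2,4-dimethoxyphenyl]-4-{4-(benzyloxy)-2-[(3R)-7-(benzyloxy)chroman-3-yl]-6-methoxyphenyl}chromane
Conditions: Et3SiH, BF3·OEt2, CH2Cl2, −78 to −20 °C
Reagents that add atoms: none
Why: Ionic hydrogenation of the lactol: BF3 ionises the anomeric C–OH to the cyclic aryloxocarbenium ion, which Et3SiH should reduce to the C2 methylene while the benzyl ethers and the C3/C4 centres are left alone at low temperature.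

Step 21
Reactants: 36 (3R,4S)-7-(benzyloxy)-3-[3-(benzyloxy)-2,4-dimethoxyphenyl]-4-{4-(benzyloxy)-2-[(3R)-7-(benzyloxy)chroman-3-yl]-6-methoxyphenyl}chromane
Product: 37 (3R,4S)-3-(3-hydroxy-2,4-dimethoxyphenyl)-4-{4-hydroxy-2-[(3R)-7-hydroxychroman-3-yl]-6-methoxyphenyl}chroman-7-ol (CNP0305801.1)
Conditions: H2 (1 atm), Pd/C (10 %), EtOAc/MeOH, rt
Reagents that add atoms: none
Why: Catalytic hydrogenolysis should remove the four benzyl ethers; the chroman C–O bonds are not benzylic and the diarylmethine C4–H is inert, so the three stereocentres are retained.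

## Compound list

1 | 2-bromo-3-methoxybenzoic acid | COc1cccc(C(=O)O)c1Br | starting material
2 | 2-bromo-3-methoxybenzoyl chloride | COc1cccc(C(=O)Cl)c1Br | intermediate
3 | 1-(2-bromo-3-methoxyphenyl)-2-diazoethan-1-one | COc1cccc(C(=O)C=[N+]=[N-])c1Br | intermediate
4 | methyl 2-(2-bromo-3-methoxyphenyl)acetate | COc1cccc(CC(=O)OC)c1Br | intermediate
5 | methyl 2-[2-bromo-3-methoxy-5-(4,4,5,5-tetramethyl-1,3,2-dioxaborolan-2-yl)phenyl]acetate | COc1cc(B2OC(C)(C)C(C)(C)O2)cc(CC(=O)OC)c1Br | intermediate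
6 | methyl 2-(2-bromo-5-hydroxy-3-methoxyphenyl)acetate | COc1cc(O)cc(CC(=O)OC)c1Br | intermediate
7 | methyl 2-[5-(benzyloxy)-2-bromo-3-methoxyphenyl]acetate | COc1cc(OCc2ccccc2)cc(CC(=O)OC)c1Br | intermediate
8 | 2-[5-(benzyloxy)-2-bromo-3-methoxyphenyl]acetic acid | COc1cc(OCc2ccccc2)cc(CC(=O)O)c1Br | intermediate
9 | (4R)-4-benzyl-1,3-oxazolidin-2-one | O=C1OC[C@@H](Cc2ccccc2)N1 | starting material
10 | [5-(benzyloxy)-2-bromo-3-methoxyphenyl]acetic pivalic anhydride | COc1cc(OCc2ccccc2)cc(CC(=O)OC(=O)C(C)(C)C)c1Br | intermediate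
11 | (4R)-4-benzyl-3-{[5-(benzyloxy)-2-bromo-3-methoxyphenyl]acetyl}-1,3-oxazolidin-2-one | COc1cc(OCc2ccccc2)cc(CC(=O)N2[C@H](Cc3ccccc3)COC2=O)c1Br | intermediate
12 | 4-(benzyloxy)-2-hydroxybenzaldehyde | O=Cc1ccc(OCc2ccccc2)cc1O | starting material
13 | 4-(benzyloxy)-2-[(tert-butyldimethylsilyl)oxy]benzaldehyde | O=Cc1ccc(OCc2ccccc2)cc1O[Si](C)(C)C(C)(C)C | intermediate
14 | {4-(benzyloxy)-2-[(tert-butyldimethylsilyl)oxy]phenyl}methanol | OCc1ccc(OCc2ccccc2)cc1O[Si](C)(C)C(C)(C)C | intermediate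
15 | [5-(benzyloxy)-2-(bromomethyl)phenoxy](tert-butyl)dimethylsilane | BrCc1ccc(OCc2ccccc2)cc1O[Si](C)(C)C(C)(C)C | intermediate
16 | sodium (Z)-enolate of imide 11 | [Na+].[O-]/C(=C\c1cc(OCc2ccccc2)cc(OC)c1Br)N1[C@H](Cc2ccccc2)COC1=O | intermediate
17 | (4R)-4-benzyl-3-[(2R)-2-[5-(benzyloxy)-2-bromo-3-methoxyphenyl]-3-{4-(benzyloxy)-2-[(tert-butyldimethylsilyl)oxy]phenyl}propanoyl]-1,3-oxazolidin-2-one | COc1cc(OCc2ccccc2)cc([C@@H](Cc2ccc(OCc3ccccc3)cc2O[Si](C)(C)C(C)(C)C)C(=O)N2[C@H](Cc3ccccc3)COC2=O)c1Br | intermediate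
18 | (2R)-2-[5-(benzyloxy)-2-bromo-3-methoxyphenyl]-3-{4-(benzyloxy)-2-[(tert-butyldimethylsilyl)oxy]phenyl}propan-1-ol | COc1cc(OCc2ccccc2)cc([C@@H](Cc2ccc(OCc3ccccc3)cc2O[Si](C)(C)C(C)(C)C)CO)c1Br | intermediate
19 | 5-(benzyloxy)-2-[(2R)-2-[5-(benzyloxy)-2-bromo-3-methoxyphenyl]-3-hydroxypropyl]phenol | COc1cc(OCc2ccccc2)cc([C@@H](Cc2ccc(OCc3ccccc3)cc2O)CO)c1Br | intermediate
20 | (3R)-7-(benzyloxy)-3-[5-(benzyloxy)-2-bromo-3-methoxyphenyl]chromane | COc1cc(OCc2ccccc2)cc([C@@H]2COc3cc(OCc4ccccc4)ccc3C2)c1Br | intermediate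
21 | 5-(benzyloxy)-2-formylphenyl tert-butyl carbonate | O=Cc1ccc(OCc2ccccc2)cc1OC(=O)OC(C)(C)C | intermediate
22 | 2,6-dimethoxyphenol | COc1cccc(OC)c1O | starting material
23 | 2-(benzyloxy)-1,3-dimethoxybenzene | COc1cccc(OC)c1OCc1ccccc1 | intermediate
24 | N-[3-(benzyloxy)-2,4-dimethoxybenzylidene]-N-methylmethanaminium chloride | C[N+](C)=Cc1ccc(OC)c(OCc2ccccc2)c1OC.[Cl-] | intermediate
25 | 3-(benzyloxy)-2,4-dimethoxybenzaldehyde | COc1ccc(C=O)c(OC)c1OCc1ccccc1 | intermediate
26 | 2-(benzyloxy)-1,3-dimethoxy-4-(2-methoxyethenyl)benzene (E/Z mixture) | COC=Cc1ccc(OC)c(OCc2ccccc2)c1OC | intermediate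
27 | 2-[3-(benzyloxy)-2,4-dimethoxyphenyl]acetaldehyde | COc1ccc(CC=O)c(OC)c1OCc1ccccc1 | intermediate
28 | (2R)-2-{diphenyl[(trimethylsilyl)oxy]methyl}pyrrolidine | C[Si](C)(C)OC(c1ccccc1)(c1ccccc1)[C@H]1CCCN1 | starting material
29 | (2R)-1-{(E)-2-[3-(benzyloxy)-2,4-dimethoxyphenyl]ethenyl}-2-{diphenyl[(trimethylsilyl)oxy]methyl}pyrrolidine | COc1ccc(/C=C/N2CCC[C@@H]2C(c2ccccc2)(c2ccccc2)O[Si](C)(C)C)c(OC)c1OCc1ccccc1 | intermediate
30 | {4-(benzyloxy)-2-[(3R)-7-(benzyloxy)chroman-3-yl]-6-methoxyphenyl}lithium | COc1cc(OCc2ccccc2)cc([C@@H]2COc3cc(OCc4ccccc4)ccc3C2)c1[Li] | intermediate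
31 | lithium {4-(benzyloxy)-2-[(tert-butoxycarbonyl)oxy]phenyl}{4-(benzyloxy)-2-[(3R)-7-(benzyloxy)chroman-3-yl]-6-methoxyphenyl}methanolate (both carbinol epimers) | [Li+].[O-]C(c1ccc(OCc2ccccc2)cc1OC(=O)OC(C)(C)C)c1c(OC)cc(OCc2ccccc2)cc1[C@@H]1COc2cc(OCc3ccccc3)ccc2C1 | intermediate
32 | lithium 5-(benzyloxy)-2-[{4-(benzyloxy)-2-[(3R)-7-(benzyloxy)chroman-3-yl]-6-methoxyphenyl}[(tert-butoxycarbonyl)oxy]methyl]phenolate | [Li+].[O-]c1cc(OCc2ccccc2)ccc1C(OC(=O)OC(C)(C)C)c1c(OC)cc(OCc2ccccc2)cc1[C@@H]1COc2cc(OCc3ccccc3)ccc2C1 | intermediate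
33 | (6E)-3-(benzyloxy)-6-({4-(benzyloxy)-2-[(3R)-7-(benzyloxy)chroman-3-yl]-6-methoxyphenyl}methylidene)cyclohexa-2,4-dien-1-one | O=C1C=C(OCc2ccccc2)C=C/C1=C\c1c(OC)cc(OCc2ccccc2)cc1[C@@H]1COc2cc(OCc3ccccc3)ccc2C1 | intermediate
34 | (2R)-1-[(3R,4S)-7-(benzyloxy)-3-[3-(benzyloxy)-2,4-dimethoxyphenyl]-4-{4-(benzyloxy)-2-[(3R)-7-(benzyloxy)chroman-3-yl]-6-methoxyphenyl}chroman-2-yl]-2-{diphenyl[(trimethylsilyl)oxy]methyl}pyrrolidine (chroman C2 unassigned) | COc1ccc([C@@H]2C(N3CCC[C@@H]3C(c3ccccc3)(c3ccccc3)O[Si](C)(C)C)Oc3cc(OCc4ccccc4)ccc3[C@H]2c2c(OC)cc(OCc3ccccc3)cc2[C@@H]2COc3cc(OCc4ccccc4)ccc3C2)c(OC)c1OCc1ccccc1 | intermediate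
35 | (3R,4S)-7-(benzyloxy)-3-[3-(benzyloxy)-2,4-dimethoxyphenyl]-4-{4-(benzyloxy)-2-[(3R)-7-(benzyloxy)chroman-3-yl]-6-methoxyphenyl}chroman-2-ol (C2 epimers) | COc1ccc([C@@H]2C(O)Oc3cc(OCc4ccccc4)ccc3[C@H]2c2c(OC)cc(OCc3ccccc3)cc2[C@@H]2COc3cc(OCc4ccccc4)ccc3C2)c(OC)c1OCc1ccccc1 | intermediate
36 | (3R,4S)-7-(benzyloxy)-3-[3-(benzyloxy)-2,4-dimethoxyphenyl]-4-{4-(benzyloxy)-2-[(3R)-7-(benzyloxy)chroman-3-yl]-6-methoxyphenyl}chromane | COc1ccc([C@@H]2COc3cc(OCc4ccccc4)ccc3[C@H]2c2c(OC)cc(OCc3ccccc3)cc2[C@@H]2COc3cc(OCc4ccccc4)ccc3C2)c(OC)c1OCc1ccccc1 | intermediate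
37 | (3R,4S)-3-(3-hydroxy-2,4-dimethoxyphenyl)-4-{4-hydroxy-2-[(3R)-7-hydroxychroman-3-yl]-6-methoxyphenyl}chroman-7-ol | COc1ccc([C@@H]2COc3cc(O)ccc3[C@H]2c2c(OC)cc(O)cc2[C@@H]2COc3cc(O)ccc3C2)c(OC)c1O | target

## Step count and risks

Total step count: 21. Longest linear sequence: 13 steps (steps 1–6, 10–13, 19–21).

Steps most likely to fail:

1. Step 19 (Proposed new method). The hindered methide carbon of 33 may be attacked too slowly by the bulky enamine, so that oligomerisation of the quinone methide or its capture by tert-butoxide takes over, and face selection at C4 may be incomplete. The fallback uses known chemistry and sets out from 20. Aryllithium 30 (from 20, t-BuLi, THF, −78 °C) is added to aldehyde 13 to give the silyl-protected diarylmethanol {4-(benzyloxy)-2-[(tert-butyldimethylsilyl)oxy]phenyl}{4-(benzyloxy)-2-[(3R)-7-(benzyloxy)chroman-3-yl]-6-methoxyphenyl}methanol F1, and Bu4NF (THF, 0 °C) then frees the o-hydroxybenzhydrol 5-(benzyloxy)-2-[{4-(benzyloxy)-2-[(3R)-7-(benzyloxy)chroman-3-yl]-6-methoxyphenyl}(hydroxy)methyl]phenol F2. F2, aldehyde 27 (2 equiv), amine 28 (20 mol %) and PhCO2H (20 mol %) in CH2Cl2 at rt should then undergo acid-promoted dehydration to quinone methide 33 at low stationary concentration and the amine-catalysed formal [4+2] of the catalytic enamine with it. This should give lactol 35, where the route is rejoined.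

2. Step 10. Ionisation and polymerisation of the electron-rich silyloxybenzyl bromide may outrun the alkylation of the stabilised α-aryl enolate, and excess base may erode the new α-aryl centre. The fallback sets out from acid 8 and aldehyde 12 and replaces the auxiliary alkylation by catalytic asymmetric hydrogenation. Perkin condensation (Ac2O, Et3N, 110 °C) should give the coumarin 7-(benzyloxy)-3-[5-(benzyloxy)-2-bromo-3-methoxyphenyl]-2H-chromen-2-one F3. Borane reduction (BH3·THF, THF, rt to 50 °C) should convert it into the isoflav-3-ene 7-(benzyloxy)-3-[5-(benzyloxy)-2-bromo-3-methoxyphenyl]-2H-chromene F4. Asymmetric hydrogenation of the trisubstituted olefin with an iridium phosphine–oxazoline catalyst, [Ir(cod)(PHOX)][B(C6H3(CF3)2)4] (ligand enantiomer chosen for the (R)-product), H2 (50 bar), CH2Cl2, rt, should give chromane 20, where the route is rejoined.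

3. Step 20. The lactol may ionise in the wrong sense (ring opening to the hydroxy-aldehyde and its reduction), the oxocarbenium ion may lose the C3 proton and be reprotonated without selectivity, or the Lewis acid may attack the benzyl ethers or the doubly benzylic C4. The fallback sets out from 35 and avoids the cation. NaBH4 (EtOH/THF, 0 °C) reduces the open-chain aldehyde tautomer to the phenol–alcohol 5-(benzyloxy)-2-[(1S,2R)-2-[3-(benzyloxy)-2,4-dimethoxyphenyl]-1-{4-(benzyloxy)-2-[(3R)-7-(benzyloxy)chroman-3-yl]-6-methoxyphenyl}-3-hydroxypropyl]phenol F5. Intramolecular Mitsunobu etherification (PPh3, DIAD, THF, 0 °C to rt) then re-forms the O1–C2 bond and should give 36, where the route is rejoined.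

Further compounds
F1 | step 19 | {4-(benzyloxy)-2-[(tert-butyldimethylsilyl)oxy]phenyl}{4-(benzyloxy)-2-[(3R)-7-(benzyloxy)chroman-3-yl]-6-methoxyphenyl}methanol | OC(c1ccc(OCc2ccccc2)cc1O[Si](C)(C)C(C)(C)C)c1c(OC)cc(OCc2ccccc2)cc1[C@@H]1COc2cc(OCc3ccccc3)ccc2C1
F2 | step 19 | 5-(benzyloxy)-2-[{4-(benzyloxy)-2-[(3R)-7-(benzyloxy)chroman-3-yl]-6-methoxyphenyl}(hydroxy)methyl]phenol | OC(c1ccc(OCc2ccccc2)cc1O)c1c(OC)cc(OCc2ccccc2)cc1[C@@H]1COc2cc(OCc3ccccc3)ccc2C1
F3 | step 10 | 7-(benzyloxy)-3-[5-(benzyloxy)-2-bromo-3-methoxyphenyl]-2H-chromen-2-one | COc1cc(OCc2ccccc2)cc(C2=Cc3ccc(OCc4ccccc4)cc3OC2=O)c1Br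
F4 | step 10 | 7-(benzyloxy)-3-[5-(benzyloxy)-2-bromo-3-methoxyphenyl]-2H-chromene | COc1cc(OCc2ccccc2)cc(C2=Cc3ccc(OCc4ccccc4)cc3OC2)c1Br
F5 | step 20 | 5-(benzyloxy)-2-[(1S,2R)-2-[3-(benzyloxy)-2,4-dimethoxyphenyl]-1-{4-(benzyloxy)-2-[(3R)-7-(benzyloxy)chroman-3-yl]-6-methoxyphenyl}-3-hydroxypropyl]phenol | COc1ccc([C@H](CO)[C@@H](c2ccc(OCc3ccccc3)cc2O)c2c(OC)cc(OCc3ccccc3)cc2[C@@H]2COc3cc(OCc4ccccc4)ccc3C2)c(OC)c1OCc1ccccc1
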